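The six-membered carbocycle (C5–C10: C5 bears the CMe2OH group, C6 is CH2, C7 bears OH, C8 bears Me, C9 is the spiro ether carbon, C10 the spiro lactone carbon) is a masked 6,6-disubstituted 2-methylcyclohex-2-enone, with C9 as the ketone and C8/C7 as its α/β carbons. It is grown from a cyclopentanone (C9, C10, C5, C6, C7) that already holds the C5 and C10 stereocentres. Dibromocarbene adds to its silyl enol ether and the strained cyclopropane opens electrocyclically, which inserts C8 between C9 and C7 and gives the six-membered bromo-enone in one operation. The enone then relays C7–C9, and a spiro α-methylene lactone is elaborated to the orthoester cage.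

Key step: step 5

Remark on locants: C1–C3 and C19 are the δ-lactone carbons (C3 carbonyl, C19 the OCH2 on C10), C4 the carbinol carbon, C11 the oxolane CH2, C12 the quaternary C–Me, C13 the CH–Me, C14 the CH next to the γ-lactone carbonyl C18, C15 the orthoester carbon, C16 the cage O–CH, C17 the ketal carbon; β is the ring face that carries C19.

Assumption: the configuration of the SMILES is taken as absolute; (R)-BINAP in step 2 is assigned by analogy with 3-substituted cyclopentanones, and the other ligand enantiomer is used if the sense proves opposite.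

Step 1
Reactants: 1 methyl 2-oxocyclopentane-1-carboxylate
Product: 2 methyl 5-oxocyclopent-1-ene-1-carboxylate
Conditions: PhSeCl, pyridine, CH2Cl2, 0 °C; then 30% H2O2, 0 °C to rt; used at once
Reagents that add atoms: none
Why: α-Selenenylation of the β-keto ester followed by oxidation and syn-elimination of the selenoxide (selenoxide elimination) gives the doubly activated enone, which is used at once.

Step 2
Reactants: 2 methyl 5-oxocyclopent-1-ene-1-carboxylate; 3 isopropenylboronic acid pinacol ester; 4 methyl acrylate
Product: 6 methyl 1-(3-methoxy-3-oxopropyl)-2-oxo-5-(prop-1-en-2-yl)cyclopentane-1-carboxylate with the ring ester cis to the isopropenyl group, via conjugate adduct β-keto ester 5 (not isolated)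
Conditions: [Rh(cod)OH]2 (cat.), (R)-BINAP, KOH (cat.), dioxane/H2O, 35 °C; then 4, K2CO3 (cat.), rt
Reagents that add atoms: isopropenylboronic acid pinacol ester (3) CC(=C)B1OC(C)(C)C(C)(C)O1; methyl acrylate (4) C=CC(=O)OC
Why: Hayashi–Miyaura rhodium/(R)-BINAP 1,4-addition sets C5 by ligand-controlled face selection, and the β-keto ester so formed adds in a base-catalysed Michael reaction to methyl acrylate anti to the neighbouring isopropenyl group, which sets the quaternary C10 with the ring ester cis to the C5 substituent.

Step 3
Reactants: 6 keto diester with isopropenyl group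
Product: 7 methyl 5-(2-hydroxypropan-2-yl)-1-(3-methoxy-3-oxopropyl)-2-oxocyclopentane-1-carboxylate (configuration of 6)
Conditions: Mn(dpm)3 (cat.), PhSiH3, O2 (1 atm), i-PrOH, 0 °C to rt
Reagents that add atoms: dioxygen O=O
Why: Mukaiyama hydration (manganese hydride hydrogen-atom transfer to the 1,1-disubstituted alkene, then O2 trapping and reduction) gives the Markovnikov tertiary alcohol and leaves ketone and esters untouched; no stereocentre is formed.

Step 4
Reactants: 7 hydroxy keto diester
Product: 8 methyl 1-(3-methoxy-3-oxopropyl)-2-(triethylsilyloxy)-5-[2-(triethylsilyloxy)propan-2-yl]cyclopent-2-ene-1-carboxylate (configuration of 6)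
Conditions: TESOTf (2.4 equiv), Et3N, CH2Cl2, −78 to 0 °C
Reagents that add atoms: triethylsilyl trifluoromethanesulfonate CC[Si](CC)(CC)OS(=O)(=O)C(F)(F)F
Why: Soft enolization can only go towards C7 because C10 is quaternary, and the tertiary alcohol is silylated in the same operation (silyl enol ether formation and silyl protection).

Step 5
Reactants: 8 bis-silylated cyclopentene (C9=C7 silyl enol ether); 9 bromoform
Product: 11 methyl 3-bromo-1-(3-methoxy-3-oxopropyl)-2-oxo-6-[2-(triethylsilyloxy)propan-2-yl]cyclohex-3-ene-1-carboxylate with the ring ester cis to the C6 side chain (C9 ketone, C8–Br, C7=C8), via dibromocyclopropane 10 (not isolated)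
Conditions: CHBr3, KOtBu, hexane, −20 °C to rt; then toluene, 60 °C
Reagents that add atoms: bromoform (9) BrC(Br)Br
Why: Dibromocarbene adds to the electron-rich enol ether in a cheletropic [2+1] step to give the 1-silyloxy-6,6-dibromobicyclo[3.1.0]hexane 10, whose endo C–Br bond ionizes in concert with disrotatory 2π-electrocyclic opening of the internal C9–C7 bond, pushed by the silyloxy group, and loss of Et3SiBr from the oxyallyl cation gives the 2-bromocyclohex-2-enone. The closest known reaction type is the dihalocarbene ring expansion of cyclic silyl enol ethers to 2-halocycloalk-2-enones (cyclopropyl-to-allyl cation rearrangement). The three-membered ring closes by [2+1] cycloaddition, and the six-membered ring is not closed but arises by electrocyclic cleavage of the bond shared by the two fused rings. No stereocentre is created (C7, C8 and C9 leave as sp2 centres and both carbene faces converge), and C5 and C10 are not touched. The step needs regioselectivity, secured because C10 is quaternary so that only the C9=C7 enol ether exists and orbital symmetry lets only the internal bond break, and chemoselectivity, secured because the enol ether is the only alkene left after step 3.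

Step 6
Reactants: 11 bromo enone; 12 methylboronic acid
Product: 13 methyl 1-(3-methoxy-3-oxopropyl)-3-methyl-2-oxo-6-[2-(triethylsilyloxy)propan-2-yl]cyclohex-3-ene-1-carboxylate (configuration of 11)
Conditions: Pd(OAc)2 (cat.), SPhos, K3PO4, toluene/H2O, 80 °C
Reagents that add atoms: methylboronic acid (12) CB(O)O
Why: Suzuki–Miyaura coupling of the α-bromo enone puts the methyl group on C8 with retention of the alkene position.

Step 7
Reactants: 13 methyl enone diester
Product: 14 6-(hydroxymethyl)-6-(3-hydroxypropyl)-2-methyl-5-[2-(triethylsilyloxy)propan-2-yl]cyclohex-2-en-1-ol with 9β-OH, β-hydroxymethyl (C19) and β C5 side chain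
Conditions: DIBAL-H (excess), CH2Cl2, −78 to 0 °C; Rochelle salt
Reagents that add atoms: none
Why: DIBAL-H reduces both esters to primary alcohols and the enone by 1,2-addition, hydride reaching C9 anti to the axial C10 substituent so that the allylic hydroxyl is β (cis to the C10 hydroxymethyl).

Step 8
Reactants: 14 allylic alcohol triol
Product: 15 7β,8β-epoxide of 14 (epoxide cis to the 9β-hydroxyl)
Conditions: VO(acac)2 (cat.), t-BuOOH, CH2Cl2, 0 °C to rt
Reagents that add atoms: tert-butyl hydroperoxide CC(C)(C)OO
Why: Hydroxyl-directed vanadium-catalysed epoxidation delivers oxygen to C7=C8 on the face of the allylic 9β-hydroxyl, giving the 7β,8β-epoxide.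

Step 9
Reactants: 15 epoxy triol
Product: 16 tetraol with 7β-OH, 8β-methyl (8α-H), 9β-OH, C19 hydroxymethyl, 3-hydroxypropyl and the C4 silyl ether
Conditions: Cp2TiCl2 (20 mol %), Zn, 2,4,6-collidine·HCl, 1,4-cyclohexadiene, THF, rt
Reagents that add atoms: none
Why: Titanocene(III) reductive epoxide opening (Nugent–RajanBabu reaction, catalytic variant) cleaves the C8–O bond to the tertiary radical, which takes a hydrogen atom from 1,4-cyclohexadiene on the α face, anti to the two flanking β oxygen substituents, so that the C8 methyl ends β and cis to the retained 7β-hydroxyl.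

Step 10
Reactants: 16 tetraol
Product: 17 spiro δ-lactone (C3 carbonyl, C19 as OCH2) carrying the 7β,9β-diol, 8β-methyl and the C4 silyl ether
Conditions: TEMPO (20 mol %), PhI(OAc)2 (2.5 equiv), CH2Cl2, rt
Reagents that add atoms: none
Why: TEMPO/hypervalent-iodine oxidation is selective for the unhindered primary C3 alcohol, whose aldehyde is captured as the six-membered lactol by the primary C19 hydroxyl and oxidized further to the spiro δ-lactone, while the secondary alcohols survive.

Step 11
Reactants: 17 lactone diol
Product: 18 7-O-triethylsilyl ether of 17 (9β-OH free)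
Conditions: TESCl, imidazole, DMF, −20 °C
Reagents that add atoms: chlorotriethylsilane CC[Si](CC)(CC)Cl
Why: Silylation differentiates the secondary alcohols by hindrance, C7–OH reacting while C9–OH, flanked by the quaternary C10 and C8, stays free.

Step 12
Reactants: 18 mono-protected diol
Product: 19 C9 ketone (7β-OTES, 8β-methyl, spiro δ-lactone, C4 OTES)
Conditions: Dess–Martin periodinane, CH2Cl2, 0 °C to rt
Reagents that add atoms: none
Why: Dess–Martin oxidation gives the C9 ketone under non-basic conditions, so the kinetically set C8 stereocentre next to it is not epimerized.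

Step 13
Reactants: 19 C9 ketone; 20 ethyl 2-(bromomethyl)acrylate
Product: 21 C9-spiro α-methylene-γ-butyrolactone (lactone oxygen β, C11 α) with the spiro δ-lactone and both silyl ethers retained
Conditions: Zn (activated), THF, 50 °C; then aq. NH4Cl
Reagents that add atoms: ethyl 2-(bromomethyl)acrylate (20) C=C(CBr)C(=O)OCC
Why: Dreiding–Schmidt reaction (zinc Barbier allylation then lactonization): the allylzinc adds to the C9 ketone along the axial trajectory from the α face, because the β face is blocked by the axial C8 methyl and the axial C19 arm, and the alkoxide closes onto the ethyl ester, giving the spirolactone with O β and C11 α.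

Step 14
Reactants: 22 α-angelica lactone (5-methylfuran-2(3H)-one); 23 acetaldehyde
Product: 24 (E)-3-ethylidene-5-methylfuran-2(3H)-one
Conditions: pyrrolidine (cat.), AcOH (cat.), CH2Cl2, 0 °C to rt
Reagents that add atoms: acetaldehyde (23) CC=O
Why: Knoevenagel-type aldol condensation at the doubly activated C3 methylene of α-angelica lactone gives the thermodynamically preferred (E)-alkylidene butenolide.

Step 15
Reactants: 21 spiro α-methylene lactone; 24 (E)-3-ethylidene-5-methylfuran-2(3H)-one
Product: 27 γ-hydroxybutenolide: the spirolactone α-carbon C12 is quaternary (Me, C13), C13 carries Me and a 5-hydroxy-5-methyl-2-oxo-2,5-dihydrofuran-3-yl group (C12 and C13 as in the target, lactol carbon C17 as epimers), via lactone lithium enolate 25 (not isolated), via silyloxyfuran 26 (not isolated)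
Conditions: L-Selectride, THF, −78 °C; 24, −78 to −40 °C; TMSCl, Et3N; concentrate; dimethyldioxirane (excess), acetone/CH2Cl2, −78 to 0 °C
Reagents that add atoms: (E)-3-ethylidene-5-methylfuran-2(3H)-one (24) C/C=C1\C=C(C)OC1=O; dimethyldioxirane CC1(C)OO1
Why: Conjugate hydride reduction gives the lactone enolate 25, whose Michael addition to the exocyclic β-carbon of 24 (driven by formation of the aromatic furanolate) should proceed through a lithium-chelated closed transition state on the enolate face anti to C10, setting C12 by substrate control and C13 by the fixed enolate and (E)-acceptor geometries; O-silylation and dimethyldioxirane oxidation of the 2-silyloxyfuran (vinylogous Rubottom oxidation) then give the γ-hydroxybutenolide.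

Step 16
Reactants: 27 γ-hydroxybutenolide
Product: 28 7,4-bis-O-triethylsilyl chermebilaene B (complete orthoester cage)
Conditions: CSA (10 mol %), 4 Å MS, CH2Cl2, 0 °C to rt
Reagents that add atoms: none
Why: Proposed new method: acid catalysis should let the C17 lactol hydroxyl add to the tethered spirolactone carbonyl C15 and the hemi-orthoester hydroxyl so formed close by 5-exo-trig oxa-Michael addition onto C16 of the butenolide with protonation of C14, an isomerization whose closest known relatives are the acid-catalysed formation of spiro-orthoesters from lactones and the intramolecular oxa-Michael addition to butenolides; because the tether through C12–C13 and the cis ring fusions allow only one cage, C14, C15, C16 and C17 are all dictated by C12.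

Step 17
Reactants: 28 bis-silyl ether of the target
Product: 29 chermebilaene B
Conditions: HF·pyridine, pyridine, THF, 0 °C to rt
Reagents that add atoms: none
Why: Buffered HF·pyridine cleaves both triethylsilyl ethers (fluoride-mediated desilylation) without hydrolysing the orthoester or the lactones.

Compound list
1 | methyl 2-oxocyclopentane-1-carboxylate | COC(=O)C1CCCC1=O | starting material
2 | methyl 5-oxocyclopent-1-ene-1-carboxylate | COC(=O)C1=CCCC1=O | intermediate
3 | isopropenylboronic acid pinacol ester | CC(=C)B1OC(C)(C)C(C)(C)O1 | starting material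
4 | methyl acrylate | C=CC(=O)OC | starting material
5 | methyl 2-oxo-5-(prop-1-en-2-yl)cyclopentane-1-carboxylate (C5 set, ester-bearing carbon labile, trans shown) | C1C[C@@H](C(C)=C)[C@H](C(=O)OC)C1=O | intermediate
6 | methyl 1-(3-methoxy-3-oxopropyl)-2-oxo-5-(prop-1-en-2-yl)cyclopentane-1-carboxylate, ring ester cis to isopropenyl | C1C[C@@H](C(C)=C)[C@](C(=O)OC)(CCC(=O)OC)C1=O | intermediate
7 | methyl 5-(2-hydroxypropan-2-yl)-1-(3-methoxy-3-oxopropyl)-2-oxocyclopentane-1-carboxylate | C1C[C@@H](C(C)(C)O)[C@](C(=O)OC)(CCC(=O)OC)C1=O | intermediate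
8 | methyl 1-(3-methoxy-3-oxopropyl)-2-(triethylsilyloxy)-5-[2-(triethylsilyloxy)propan-2-yl]cyclopent-2-ene-1-carboxylate | C1C[C@@H](C(C)(C)O[Si](CC)(CC)CC)[C@](C(=O)OC)(CCC(=O)OC)C=1O[Si](CC)(CC)CC | intermediate
9 | bromoform | BrC(Br)Br | starting material
10 | 6,6-dibromo-1-(triethylsilyloxy)bicyclo[3.1.0]hexane adduct of 8 (either cyclopropane face, both converge) | BrC1(Br)C2C[C@@H](C(C)(C)O[Si](CC)(CC)CC)[C@](C(=O)OC)(CCC(=O)OC)C12O[Si](CC)(CC)CC | intermediate
11 | methyl 3-bromo-1-(3-methoxy-3-oxopropyl)-2-oxo-6-[2-(triethylsilyloxy)propan-2-yl]cyclohex-3-ene-1-carboxylate, ester cis to the C6 side chain | BrC1=CC[C@@H](C(C)(C)O[Si](CC)(CC)CC)[C@](C(=O)OC)(CCC(=O)OC)C1=O | intermediate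
12 | methylboronic acid | CB(O)O | starting material
13 | methyl 1-(3-methoxy-3-oxopropyl)-3-methyl-2-oxo-6-[2-(triethylsilyloxy)propan-2-yl]cyclohex-3-ene-1-carboxylate | CC1=CC[C@@H](C(C)(C)O[Si](CC)(CC)CC)[C@](C(=O)OC)(CCC(=O)OC)C1=O | intermediate
14 | 6-(hydroxymethyl)-6-(3-hydroxypropyl)-2-methyl-5-[2-(triethylsilyloxy)propan-2-yl]cyclohex-2-en-1-ol (9β-OH) | CC1=CC[C@@H](C(C)(C)O[Si](CC)(CC)CC)[C@](CO)(CCCO)[C@H]1O | intermediate
15 | 7β,8β-epoxide of 14 | O1[C@@]2(C)[C@@H]1C[C@@H](C(C)(C)O[Si](CC)(CC)CC)[C@](CO)(CCCO)[C@H]2O | intermediate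
16 | tetraol with 7β-OH, 8β-Me, 9β-OH | C[C@H]1[C@@H](O)C[C@@H](C(C)(C)O[Si](CC)(CC)CC)[C@](CO)(CCCO)[C@H]1O | intermediate
17 | spiro δ-lactone 7β,9β-diol | C[C@H]1[C@@H](O)C[C@@H](C(C)(C)O[Si](CC)(CC)CC)[C@]2(CCC(=O)OC2)[C@H]1O | intermediate
18 | 7-O-triethylsilyl ether of 17 | C[C@H]1[C@@H](O[Si](CC)(CC)CC)C[C@@H](C(C)(C)O[Si](CC)(CC)CC)[C@]2(CCC(=O)OC2)[C@H]1O | intermediate
19 | C9 ketone | C[C@H]1[C@@H](O[Si](CC)(CC)CC)C[C@@H](C(C)(C)O[Si](CC)(CC)CC)[C@]2(CCC(=O)OC2)C1=O | intermediate
20 | ethyl 2-(bromomethyl)acrylate | C=C(CBr)C(=O)OCC | starting material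
21 | C9-spiro α-methylene-γ-butyrolactone | C[C@H]1[C@@H](O[Si](CC)(CC)CC)C[C@@H](C(C)(C)O[Si](CC)(CC)CC)[C@]2(CCC(=O)OC2)[C@]12CC(=C)C(=O)O2 | intermediate
22 | α-angelica lactone | CC1=CCC(=O)O1 | starting material
23 | acetaldehyde | CC=O | starting material
24 | (E)-3-ethylidene-5-methylfuran-2(3H)-one | C/C=C1\C=C(C)OC1=O | intermediate
25 | lithium enolate of the α-methyl spirolactone | C[C@H]1[C@@H](O[Si](CC)(CC)CC)C[C@@H](C(C)(C)O[Si](CC)(CC)CC)[C@]2(CCC(=O)OC2)[C@]12CC(C)=C(O[Li])O2 | intermediate
26 | 5-methyl-2-(trimethylsilyloxy)furan-3-yl Michael adduct | C[C@H]1[C@@H](O[Si](CC)(CC)CC)C[C@@H](C(C)(C)O[Si](CC)(CC)CC)[C@]2(CCC(=O)OC2)[C@]12C[C@](C)([C@@H](C)c3cc(C)oc3O[Si](C)(C)C)C(=O)O2 | intermediate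
27 | γ-hydroxybutenolide (C17 epimers) | C[C@H]1[C@@H](O[Si](CC)(CC)CC)C[C@@H](C(C)(C)O[Si](CC)(CC)CC)[C@]2(CCC(=O)OC2)[C@]12C[C@](C)([C@@H](C)C3=CC(C)(O)OC3=O)C(=O)O2 | intermediate
28 | 7,4-bis-O-triethylsilyl chermebilaene B | C[C@H]1[C@@H](O[Si](CC)(CC)CC)C[C@@H](C(C)(C)O[Si](CC)(CC)CC)[C@]2(CCC(=O)OC2)[C@]12C[C@]1(C)[C@@H](C)[C@H]3C(=O)O[C@@]4(C)O[C@@]1(O[C@@H]34)O2 | intermediate
29 | chermebilaene B | C[C@H]1[C@@H](O)C[C@@H](C(C)(C)O)[C@]2(CCC(=O)OC2)[C@]12C[C@]1(C)[C@@H](C)[C@H]3C(=O)O[C@@]4(C)O[C@@]1(O[C@@H]34)O2 | target

Total step count: 17. Longest linear sequence: 16 steps (steps 1–13 and 15–17; step 14 is a one-step side branch).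

Steps most likely to fail

Step 16 (proposed new method). The hemi-orthoester may revert faster than it is trapped by the conjugate addition, so that no cage forms, or the acid may instead dehydrate the lactol or cleave the silyl ethers. The fallback uses the known Lewis-acid epoxy ester–orthoester rearrangement. It sets out from 26, intercepted before the oxidation of step 15. Mild protodesilylation (AcOH, MeOH/THF, −40 °C) gives the 3H-furan-2-one, the enol lactone F1, with C14 equilibrated by a trace of DBU if needed. Dimethyldioxirane epoxidizes its enol ester double bond anti to the C13 substituent to give the acyloxy epoxide F2. BF3·OEt2 (or Cp2ZrCl2/AgClO4) in CH2Cl2 should then let the spirolactone carbonyl oxygen open the epoxide at C16 with inversion, and the C17 hemiketal oxygen, after ring–chain equilibration, close onto the dioxacarbenium ion at C15. The route is rejoined at 28.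

Step 15. Face selection at the enolate may be poor, or the relative topicity of the C12–C13 bond formation may be lost; proton transfer from the acceptor may also quench the enolate. The fallback replaces the lithium-chelated addition by an open-transition-state Mukaiyama–Michael reaction. It sets out from 21: L-Selectride reduction and O-silylation (TBSCl, HMPA) give the silyl ketene acetal F3. Addition of F3 to 24 with catalytic TBSOTf in CH2Cl2 at −78 °C, with silyl transfer, gives the tert-butyldimethylsilyloxyfuran F4. Dimethyldioxirane oxidizes F4, and the route is rejoined at 27.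

Step 9. Hydrogen-atom transfer to the C8 radical may be poorly face-selective, or a second reduction may lead to β-elimination and deoxygenation to the alkene. The fallback separates C–O cleavage from C–H formation. It sets out from 15: the aluminium amide Et2Al–TMP in toluene at 0 °C removes a proton of the C8 methyl group syn to the epoxide and gives the exocyclic allylic alcohol F5 (C8=CH2, 7β-OH). Hydrogenation (H2, Pd/C, EtOAc) should occur from the α face, because the β face is screened by the axial C19 hydroxymethyl group and the two β hydroxyls. The route is rejoined at 16.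

Further compounds
F1 | step 16 | 3-substituted 5-methylfuran-2(3H)-one (enol lactone) from protodesilylation of 26 | C[C@H]1[C@@H](O[Si](CC)(CC)CC)C[C@@H](C(C)(C)O[Si](CC)(CC)CC)[C@]2(CCC(=O)OC2)[C@]12C[C@](C)([C@@H](C)[C@H]3C(=O)OC(C)=C3)C(=O)O2
F2 | step 16 | C16–C17 epoxide of F1, anti to the C13 substituent | C[C@H]1[C@@H](O[Si](CC)(CC)CC)C[C@@H](C(C)(C)O[Si](CC)(CC)CC)[C@]2(CCC(=O)OC2)[C@]12C[C@](C)([C@@H](C)[C@H]3C(=O)O[C@]4(C)O[C@H]34)C(=O)O2
F3 | step 15 | tert-butyldimethylsilyl ketene acetal of the α-methyl spirolactone | C[C@H]1[C@@H](O[Si](CC)(CC)CC)C[C@@H](C(C)(C)O[Si](CC)(CC)CC)[C@]2(CCC(=O)OC2)[C@]12CC(C)=C(O[Si](C)(C)C(C)(C)C)O2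
F4 | step 15 | 2-(tert-butyldimethylsilyloxy)-5-methylfuran-3-yl Michael adduct | C[C@H]1[C@@H](O[Si](CC)(CC)CC)C[C@@H](C(C)(C)O[Si](CC)(CC)CC)[C@]2(CCC(=O)OC2)[C@]12C[C@](C)([C@@H](C)c3cc(C)oc3O[Si](C)(C)C(C)(C)C)C(=O)O2
F5 | step 9 | exocyclic allylic alcohol (C8=CH2, 7β-OH, 9β-OH) | C=C1[C@@H](O)C[C@@H](C(C)(C)O[Si](CC)(CC)CC)[C@](CO)(CCCO)[C@H]1O
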